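**Retrosynthetic overview**
- Last bond: the exocyclic C2–NH–C(=N) link, made by condensing a 2-aminoimidazole with preformed 1-methylparabanic acid; global desilylation follows.
- C2–N: lithiation/azidation of the imidazole C2–H and azide reduction, carried out on the bis-silyl ether of the carbinol.
- Stereocentre: the (R)-carbinol comes from the prochiral (4-methoxyphenyl)(imidazol-4-yl) ketone by ketoreductase-catalysed reduction.
- C5–benzyl and C4–acyl bonds: two successive iodine–magnesium exchanges on 4,5-diiodo-1-methylimidazole (C5 first: aldehyde addition then ionic deoxygenation; C4 second: Weinreb acylation).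
- Ring order: no ring is built; the imidazole, both benzene rings and the trione heterocycle are bought intact and only decorated.

Assumption: an (R)-selective ketoreductase for ketone 11 is found by screening a commercial engineered panel, in which both enantiopreferences are normally represented.

Abbreviations: TIPS = triisopropylsilyl, TBS = tert-butyldimethylsilyl, BSA = N,O-bis(trimethylsilyl)acetamide, TBAF = tetrabutylammonium fluoride, TsN3 = 4-methylbenzenesulfonyl azide.

**Route**

Step 1
Reactants: 1 4-hydroxybenzaldehyde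
Product: 2 4-(triisopropylsilyloxy)benzaldehyde
Conditions: TIPSCl (1.1 equiv), imidazole (2 equiv), DMF, 0 °C to rt
Reagents that add atoms: triisopropylsilyl chloride, CC(C)[Si](Cl)(C(C)C)C(C)C
Why: Imidazole-promoted O-silylation of the phenol (silyl ether protection) removes the acidic OH before the Grignard chemistry and gives an aryl ether that tolerates TFA.

Step 2
Reactants: 3 4,5-diiodo-1H-imidazole
Product: 4 4,5-diiodo-1-methyl-1H-imidazole
Conditions: MeI (1.05 equiv), K2CO3, DMF, 0 °C to rt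
Reagents that add atoms: iodomethane, CI
Why: SN2 N-alkylation of the imidazolide gives one isomer only, because the two ring nitrogens of 3 are equivalent by tautomerism.

Step 3
Reactants: 4 4,5-diiodo-1-methyl-1H-imidazole; 2 4-(triisopropylsilyloxy)benzaldehyde
Product: 6 (4-iodo-1-methyl-1H-imidazol-5-yl)[4-(triisopropylsilyloxy)phenyl]methanol (racemic), via imidazol-5-ylmagnesium bromide 5 (not isolated)
Conditions: EtMgBr (1.05 equiv, Et2O solution), CH2Cl2, rt, 30 min; then 2, rt; H2O quench
Reagents that add atoms: none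
Why: Iodine–magnesium exchange is selective for C5, next to the N-methyl nitrogen, and the heteroaryl Grignard reagent adds 1,2 to the aldehyde; the carbinol is racemic, which does not matter because this carbon becomes CH2 in step 4.

Step 4
Reactants: 6 (4-iodo-1-methyl-1H-imidazol-5-yl)[4-(triisopropylsilyloxy)phenyl]methanol
Product: 7 4-iodo-1-methyl-5-[4-(triisopropylsilyloxy)benzyl]-1H-imidazole
Conditions: Et3SiH (4 equiv), TFA, CH2Cl2, 0 °C to rt
Reagents that add atoms: none
Why: Ionic hydrogenation, in which acid ionises the doubly activated benzylic carbinol and the silane delivers hydride, while the carbon–iodine bond and the aryl TIPS ether are inert.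

Step 5
Reactants: 7 4-iodo-1-methyl-5-[4-(triisopropylsilyloxy)benzyl]-1H-imidazole; 8 N,4-dimethoxy-N-methylbenzamide
Product: 10 (4-methoxyphenyl){1-methyl-5-[4-(triisopropylsilyloxy)benzyl]-1H-imidazol-4-yl}methanone, via imidazol-4-ylmagnesium bromide 9 (not isolated)
Conditions: EtMgBr (1.05 equiv), CH2Cl2, rt, 1 h; then 8, rt to 40 °C; H2O quench
Reagents that add atoms: none
Why: A second iodine–magnesium exchange at C4 is followed by Weinreb ketone synthesis, where the chelated tetrahedral adduct prevents over-addition and gives the prochiral diaryl ketone directly.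

Step 6
Reactants: 10 (4-methoxyphenyl){1-methyl-5-[4-(triisopropylsilyloxy)benzyl]-1H-imidazol-4-yl}methanone
Product: 11 [5-(4-hydroxybenzyl)-1-methyl-1H-imidazol-4-yl](4-methoxyphenyl)methanone
Conditions: TBAF (1.2 equiv), AcOH (1.2 equiv), THF, 0 °C to rt
Reagents that add atoms: none
Why: Fluoride-induced cleavage of the aryl silyl ether (desilylation) gives a smaller, water-compatible substrate for the enzyme.

Step 7
Reactants: 11 [5-(4-hydroxybenzyl)-1-methyl-1H-imidazol-4-yl](4-methoxyphenyl)methanone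
Product: 12 4-({4-[(R)-hydroxy(4-methoxyphenyl)methyl]-1-methyl-1H-imidazol-5-yl}methyl)phenol
Conditions: (R)-selective ketoreductase (NADPH-dependent alcohol dehydrogenase, an oxidoreductase), NADP+ (cat.), iPrOH (20 vol%), DMSO (10 vol%), K2HPO4/KH2PO4 buffer pH 7.0, MgSO4 (2 mM), 30 °C, 24 h
Reagents that add atoms: none
Why: Enzymatic asymmetric ketone reduction, in which the ketoreductase binds the two different aryl groups in its chiral pocket and delivers hydride from NADPH to the Si face of the carbonyl, setting the (R)-carbinol while isopropanol recycles the cofactor.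

Step 8
Reactants: 12 4-({4-[(R)-hydroxy(4-methoxyphenyl)methyl]-1-methyl-1H-imidazol-5-yl}methyl)phenol
Product: 13 4-[(R)-(tert-butyldimethylsilyloxy)(4-methoxyphenyl)methyl]-5-[4-(tert-butyldimethylsilyloxy)benzyl]-1-methyl-1H-imidazole
Conditions: TBSCl (3 equiv), imidazole (6 equiv), DMAP (cat.), DMF, rt to 40 °C
Reagents that add atoms: tert-butyldimethylsilyl chloride, CC(C)(C)[Si](C)(C)Cl
Why: Bis-silylation under non-ionising, weakly basic conditions protects both hydroxyls without touching the C–O bond of the stereocentre and leaves no acidic O–H for the lithiation.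

Step 9
Reactants: 13 4-[(R)-(tert-butyldimethylsilyloxy)(4-methoxyphenyl)methyl]-5-[4-(tert-butyldimethylsilyloxy)benzyl]-1-methyl-1H-imidazole
Product: 15 2-azido-4-[(R)-(tert-butyldimethylsilyloxy)(4-methoxyphenyl)methyl]-5-[4-(tert-butyldimethylsilyloxy)benzyl]-1-methyl-1H-imidazole, via 2-lithioimidazole 14 (not isolated)
Conditions: n-BuLi (1.1 equiv), THF, −78 °C, 30 min; then TsN3 (1.2 equiv), −78 °C to rt
Reagents that add atoms: 4-methylbenzenesulfonyl azide, Cc1ccc(cc1)S(=O)(=O)N=[N+]=[N-]
Why: Lithiation–azidation, in which the most acidic ring C–H (C2 of the N-methylimidazole) is removed kinetically at −78 °C and the carbanion takes an azide group from tosyl azide, leaving the silyl-protected stereocentre alone.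

Step 10
Reactants: 15 2-azido-4-[(R)-(tert-butyldimethylsilyloxy)(4-methoxyphenyl)methyl]-5-[4-(tert-butyldimethylsilyloxy)benzyl]-1-methyl-1H-imidazole
Product: 16 4-[(R)-(tert-butyldimethylsilyloxy)(4-methoxyphenyl)methyl]-5-[4-(tert-butyldimethylsilyloxy)benzyl]-1-methyl-1H-imidazol-2-amine
Conditions: H2 (1 atm), Pd/CaCO3 poisoned with Pb(OAc)2, EtOH, rt
Reagents that add atoms: none
Why: Chemoselective catalytic hydrogenation of the azide to the amine over poisoned palladium, which does not hydrogenolyse the doubly benzylic C–O bond.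

Step 11
Reactants: 16 4-[(R)-(tert-butyldimethylsilyloxy)(4-methoxyphenyl)methyl]-5-[4-(tert-butyldimethylsilyloxy)benzyl]-1-methyl-1H-imidazol-2-amine; 17 1-methylimidazolidine-2,4,5-trione (1-methylparabanic acid)
Product: 19 5-({4-[(R)-(tert-butyldimethylsilyloxy)(4-methoxyphenyl)methyl]-5-[4-(tert-butyldimethylsilyloxy)benzyl]-1-methyl-1H-imidazol-2-yl}amino)-3-methylimidazole-2,4-dione, via O-silyl imidate 18 (not isolated)
Conditions: 17, BSA (3 equiv), MeCN, 80 °C, 1 h; evaporate; then 16, toluene, 110 °C; aqueous work-up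
Reagents that add atoms: none
Why: Silyl-mediated condensation, in which BSA turns the imide N–H/C=O of 17 into an O-silyl imidate that undergoes addition–elimination with the exocyclic amine at the carbonyl carbon next to the former NH, giving the amidine link with loss of silanol.

Step 12
Reactants: 19 5-({4-[(R)-(tert-butyldimethylsilyloxy)(4-methoxyphenyl)methyl]-5-[4-(tert-butyldimethylsilyloxy)benzyl]-1-methyl-1H-imidazol-2-yl}amino)-3-methylimidazole-2,4-dione
Product: 20 5-({5-(4-hydroxybenzyl)-4-[(R)-hydroxy(4-methoxyphenyl)methyl]-1-methyl-1H-imidazol-2-yl}amino)-3-methylimidazole-2,4-dione (CNP0181743.1)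
Conditions: TBAF (3 equiv), AcOH (3 equiv), THF, 0 °C to rt
Reagents that add atoms: none
Why: Buffered fluoride desilylation removes both TBS ethers near neutral pH, so the ionisable diaryl carbinol keeps its (R) configuration and the base-sensitive dioxoimidazoline ring survives.

**Compound list**

1 | 4-hydroxybenzaldehyde | O=Cc1ccc(O)cc1 | starting material
2 | 4-(triisopropylsilyloxy)benzaldehyde | O=Cc1ccc(O[Si](C(C)C)(C(C)C)C(C)C)cc1 | intermediate
3 | 4,5-diiodo-1H-imidazole | Ic1nc[nH]c1I | starting material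
4 | 4,5-diiodo-1-methyl-1H-imidazole | Cn1cnc(I)c1I | intermediate
5 | (4-iodo-1-methyl-1H-imidazol-5-yl)magnesium bromide | Cn1cnc(I)c1[Mg]Br | intermediate
6 | (4-iodo-1-methyl-1H-imidazol-5-yl)[4-(triisopropylsilyloxy)phenyl]methanol (racemic) | Cn1cnc(I)c1C(O)c1ccc(O[Si](C(C)C)(C(C)C)C(C)C)cc1 | intermediate
7 | 4-iodo-1-methyl-5-[4-(triisopropylsilyloxy)benzyl]-1H-imidazole | Cn1cnc(I)c1Cc1ccc(O[Si](C(C)C)(C(C)C)C(C)C)cc1 | intermediate
8 | N,4-dimethoxy-N-methylbenzamide | COc1ccc(cc1)C(=O)N(C)OC | starting material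
9 | {1-methyl-5-[4-(triisopropylsilyloxy)benzyl]-1H-imidazol-4-yl}magnesium bromide | Cn1cnc([Mg]Br)c1Cc1ccc(O[Si](C(C)C)(C(C)C)C(C)C)cc1 | intermediate
10 | (4-methoxyphenyl){1-methyl-5-[4-(triisopropylsilyloxy)benzyl]-1H-imidazol-4-yl}methanone | COc1ccc(cc1)C(=O)c1ncn(C)c1Cc1ccc(O[Si](C(C)C)(C(C)C)C(C)C)cc1 | intermediate
11 | [5-(4-hydroxybenzyl)-1-methyl-1H-imidazol-4-yl](4-methoxyphenyl)methanone | COc1ccc(cc1)C(=O)c1ncn(C)c1Cc1ccc(O)cc1 | intermediate
12 | 4-({4-[(R)-hydroxy(4-methoxyphenyl)methyl]-1-methyl-1H-imidazol-5-yl}methyl)phenol | COc1ccc([C@@H](O)c2ncn(C)c2Cc2ccc(O)cc2)cc1 | intermediate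
13 | 4-[(R)-(tert-butyldimethylsilyloxy)(4-methoxyphenyl)methyl]-5-[4-(tert-butyldimethylsilyloxy)benzyl]-1-methyl-1H-imidazole | COc1ccc([C@@H](O[Si](C)(C)C(C)(C)C)c2ncn(C)c2Cc2ccc(O[Si](C)(C)C(C)(C)C)cc2)cc1 | intermediate
14 | {4-[(R)-(tert-butyldimethylsilyloxy)(4-methoxyphenyl)methyl]-5-[4-(tert-butyldimethylsilyloxy)benzyl]-1-methyl-1H-imidazol-2-yl}lithium | COc1ccc([C@@H](O[Si](C)(C)C(C)(C)C)c2nc([Li])n(C)c2Cc2ccc(O[Si](C)(C)C(C)(C)C)cc2)cc1 | intermediate
15 | 2-azido-4-[(R)-(tert-butyldimethylsilyloxy)(4-methoxyphenyl)methyl]-5-[4-(tert-butyldimethylsilyloxy)benzyl]-1-methyl-1H-imidazole | COc1ccc([C@@H](O[Si](C)(C)C(C)(C)C)c2nc(N=[N+]=[N-])n(C)c2Cc2ccc(O[Si](C)(C)C(C)(C)C)cc2)cc1 | intermediate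
16 | 4-[(R)-(tert-butyldimethylsilyloxy)(4-methoxyphenyl)methyl]-5-[4-(tert-butyldimethylsilyloxy)benzyl]-1-methyl-1H-imidazol-2-amine | COc1ccc([C@@H](O[Si](C)(C)C(C)(C)C)c2nc(N)n(C)c2Cc2ccc(O[Si](C)(C)C(C)(C)C)cc2)cc1 | intermediate
17 | 1-methylimidazolidine-2,4,5-trione (1-methylparabanic acid) | CN1C(=O)NC(=O)C1=O | starting material
18 | 3-methyl-5-(trimethylsilyloxy)imidazole-2,4-dione (O-silyl imidate of 17) | CN1C(=O)N=C(O[Si](C)(C)C)C1=O | intermediate
19 | 5-({4-[(R)-(tert-butyldimethylsilyloxy)(4-methoxyphenyl)methyl]-5-[4-(tert-butyldimethylsilyloxy)benzyl]-1-methyl-1H-imidazol-2-yl}amino)-3-methylimidazole-2,4-dione | COc1ccc([C@@H](O[Si](C)(C)C(C)(C)C)c2nc(NC3=NC(=O)N(C)C3=O)n(C)c2Cc2ccc(O[Si](C)(C)C(C)(C)C)cc2)cc1 | intermediate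
20 | 5-({5-(4-hydroxybenzyl)-4-[(R)-hydroxy(4-methoxyphenyl)methyl]-1-methyl-1H-imidazol-2-yl}amino)-3-methylimidazole-2,4-dione (CNP0181743.1) | COc1ccc([C@@H](O)c2nc(NC3=NC(=O)N(C)C3=O)n(C)c2Cc2ccc(O)cc2)cc1 | target

**Totals**
Total step count: 12.
Longest linear sequence: 11 steps (3 to 20 through steps 2 to 12; equally 1 to 20 through steps 1 and 3 to 12).

**Steps most likely to fail, with fallbacks**

Step 7 (ketoreductase reduction of 11). The risk is that no panel enzyme combines useful activity with high (R)-selectivity on this bulky diaryl ketone. The fallback sets the stereocentre one stage earlier with a chemical catalyst. It sets out from silyl ketone 10, which is reduced by asymmetric transfer hydrogenation with RuCl(TsDPEN)(p-cymene) of the appropriate hand in HCO2H/Et3N (5:2) at 30 °C. The ortho-substituted, nitrogen-bearing imidazolyl group and the unhindered anisyl group are differentiated by the catalyst, and the ligand hand is fixed in a test run with Mosher ester analysis. This gives (R)-(4-methoxyphenyl){1-methyl-5-[4-(triisopropylsilyloxy)benzyl]-1H-imidazol-4-yl}methanol F1. TBAF/AcOH in THF then removes the aryl silyl ether, and the route is rejoined at 12.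

Step 9 (lithiation–azidation of 13). The risk is competing deprotonation at the doubly activated C–H of the silyloxy carbon (loss of ee or silyl migration) or poor azide transfer. The fallback functionalises C2 without a strong base. It sets out from 13, which NBS (1.05 equiv, THF, −20 °C, dark) brominates at the only free ring position to give 2-bromo-4-[(R)-(tert-butyldimethylsilyloxy)(4-methoxyphenyl)methyl]-5-[4-(tert-butyldimethylsilyloxy)benzyl]-1-methyl-1H-imidazole F2. Palladium-catalysed C–N coupling with benzophenone imine (Pd2(dba)3, tBuBrettPhos, Cs2CO3, toluene, 90 °C) gives N-(diphenylmethylidene)-4-[(R)-(tert-butyldimethylsilyloxy)(4-methoxyphenyl)methyl]-5-[4-(tert-butyldimethylsilyloxy)benzyl]-1-methyl-1H-imidazol-2-amine F3. Transimination with NH2OH·HCl/NaOAc in MeOH at rt releases the amine, and the route is rejoined at 16; azide 15 and step 10 are bypassed.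

Step 11 (condensation of 16 with 17). The risk is incomplete conversion, attack through the ring nitrogen, or loss of silyl groups or ee at 110 °C. The fallback builds the dioxoimidazoline ring stepwise on the exocyclic nitrogen below 60 °C. It sets out from 16, which reacts with ethyl 2-ethoxy-2-iminoacetate (EtOH, 40 °C) in a Pinner-type amidine formation to give ethyl 2-({4-[(R)-(tert-butyldimethylsilyloxy)(4-methoxyphenyl)methyl]-5-[4-(tert-butyldimethylsilyloxy)benzyl]-1-methyl-1H-imidazol-2-yl}amino)-2-iminoacetate F4. Methyl isocyanate (Et3N, CH2Cl2, 0 °C) carbamoylates the amidine NH to give ethyl 2-({4-[(R)-(tert-butyldimethylsilyloxy)(4-methoxyphenyl)methyl]-5-[4-(tert-butyldimethylsilyloxy)benzyl]-1-methyl-1H-imidazol-2-yl}amino)-2-[(methylcarbamoyl)imino]acetate F5. DBU (THF, rt to 50 °C) closes the urea N–H onto the ester, and the route is rejoined at 19.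

**Further compounds**

F1 | step 7 | (R)-(4-methoxyphenyl){1-methyl-5-[4-(triisopropylsilyloxy)benzyl]-1H-imidazol-4-yl}methanol | COc1ccc([C@@H](O)c2ncn(C)c2Cc2ccc(O[Si](C(C)C)(C(C)C)C(C)C)cc2)cc1
F2 | step 9 | 2-bromo-4-[(R)-(tert-butyldimethylsilyloxy)(4-methoxyphenyl)methyl]-5-[4-(tert-butyldimethylsilyloxy)benzyl]-1-methyl-1H-imidazole | COc1ccc([C@@H](O[Si](C)(C)C(C)(C)C)c2nc(Br)n(C)c2Cc2ccc(O[Si](C)(C)C(C)(C)C)cc2)cc1
F3 | step 9 | N-(diphenylmethylidene)-4-[(R)-(tert-butyldimethylsilyloxy)(4-methoxyphenyl)methyl]-5-[4-(tert-butyldimethylsilyloxy)benzyl]-1-methyl-1H-imidazol-2-amine | COc1ccc([C@@H](O[Si](C)(C)C(C)(C)C)c2nc(N=C(c3ccccc3)c3ccccc3)n(C)c2Cc2ccc(O[Si](C)(C)C(C)(C)C)cc2)cc1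
F4 | step 11 | ethyl 2-({4-[(R)-(tert-butyldimethylsilyloxy)(4-methoxyphenyl)methyl]-5-[4-(tert-butyldimethylsilyloxy)benzyl]-1-methyl-1H-imidazol-2-yl}amino)-2-iminoacetate | COc1ccc([C@@H](O[Si](C)(C)C(C)(C)C)c2nc(NC(=N)C(=O)OCC)n(C)c2Cc2ccc(O[Si](C)(C)C(C)(C)C)cc2)cc1
F5 | step 11 | ethyl 2-({4-[(R)-(tert-butyldimethylsilyloxy)(4-methoxyphenyl)methyl]-5-[4-(tert-butyldimethylsilyloxy)benzyl]-1-methyl-1H-imidazol-2-yl}amino)-2-[(methylcarbamoyl)imino]acetate | COc1ccc([C@@H](O[Si](C)(C)C(C)(C)C)c2nc(NC(=NC(=O)NC)C(=O)OCC)n(C)c2Cc2ccc(O[Si](C)(C)C(C)(C)C)cc2)cc1
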